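The reagent is the short partner in the flask: one reagent binds one starting material, and the recipe charges 0.400 M of it against 0.80 M of starting material.

| flask | starting material | reagent | protic impurity | remark | time |
|---|---|---|---|---|---|
| grey | 0.80 M | 0.56 M | 0.016 M | run made earlier |  |
| green | 0.80 M | 0.88 M | 0.016 M | run made earlier |  |
| flask | 0.80 M | 0.400 M | 0.0160 M |  | 30 min |

| run | time / min | target / % | isomer of the product / % |
|---|---|---|---|
| grey | 2.00 | 19 | 40 |
| grey | 6.00 | 6 | 59 |
| grey | 12.0 | 2 | 63 |
| grey | 15.0 | 5 | 62 |
| grey | 25.0 | 1 | 65 |
| green | 2.00 | 20 | 49 |
| green | 4.00 | 8 | 70 |
| green | 6.00 | 5 | 80 |
| green | 12.0 | 3 | 88 |
| green | 25.0 | 5 | 86 |

(scatter of a reading: 2 percentage points)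

- the numbers in the tables scatter with a standard deviation of 2 percentage points
- steps thought possible: starting material + reagent <-> target; starting material + protic impurity -> quenched substrate; target <-> isomer of the product
- the reaction counts as stopped when no species that holds the starting material changes by six tenths of a point or more over the second half of the time

- at 30 min, what has stopped the reaction, if anything has (the reagent has run out first / it is still moving / forward and back rates have come level / all of the starting material has reacted)
- amount of target at 30 min, in percent of the starting material charged
- amount of isomer of the product at 30 min, in percent of the starting material charged

The settings, taken one after the other, first by hand and then as the earlier runs show them: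

1. Starting material: the grey and green runs hold 0.80 M and 0.80 M, the same as the flask, so they show no effect of changing it.

2. Time: target plus isomer of the product in the grey run reads 65.0 % at 12.0 min and 66.0 % at 25.0 min, so I expect the flask to stand level at 30 min.

3. Protic impurity: its 0.0160 M can take 2.00 % of the starting material, and it should take this from the spare starting material, since the impurity charge is far smaller than the spare amount.

4. Reagent: dividing its charge by that of the starting material gives 50.0 %, the ceiling C, the most target plus isomer of the product that this limiting reagent can carry. The same division gives 70.0 % for the grey run, whose last reading falls 4 percentage points short.

The late readings of both runs, from 12.0 min in the grey run and 12.0 min in the green, give a ratio of target to isomer of the product, ρ, read with their scatter as 0.0440. At the ceiling, my reckoning for the flask is therefore 2.11 % target and 47.9 % isomer of the product, and since the last grey reading fell short of its own ceiling, I expect the sum in the flask to stand a little under C.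

The forecast says forward and back rates have come level, with 2.1 % target and 46.5 % isomer of the product, a sum just under C: “Both runs level off, so I treat the plateau as an equilibrium.”

At 30 min the flask holds 1.52 % target and 47.0 % isomer of the product, and what has stopped it is this: forward and back rates have come level.

    starting material + reagent ⇌ target (K = 2.52 /M, k = 0.427 /M/s)
    starting material + protic impurity → quenched substrate (k = 1.45 /M/s)
    target ⇌ isomer of the product (K = 31.0, k = 0.0138 /s)

In the flask, target and isomer of the product together, 48.5 %, stand 1.5 points under C, while the reagent still free at the end is 3.0 % of its own charge. In the neighbour flask charged with 0.24 M of reagent, C becomes 30.0 %, and that flask holds 0.917 % target and 28.4 % isomer of the product, together 29.3 %.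

Readings and results were computed for substances that don't exist, noise included.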